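Assumption: compounds 1, 5, 7 and 8 are taken as purchasable; 1 is the free acid of the commercial fragrance ester methyl 2,4-dihydroxy-3,6-dimethylbenzoate.

## Analysis of the target

Hypothamnolic acid (15) is a depside: two benzene rings joined only by an aryl ester, with no stereocenter and no ring other than the two arenes. Locants used below: ring A carries the ester carbonyl C7 on C1, OH on C2, CO2H on C3, OMe on C4, H on C5 and CH3 on C6; ring B carries CO2H on C1', OH on C2', CH3 on C3', OH on C4', the ester oxygen on C5' and CH3 on C6'. Ring A is pentasubstituted and ring B hexasubstituted, so the ester C7(=O)–O–C5' is flanked by four ortho substituents (C2–OH, C6–CH3, C4'–OH, C6'–CH3). Ring A holds two carboxyl carbons (C7 and the carboxyl on C3) that both sit next to C2–OH and must be told apart, one as the ester and one as the free acid; only one of its two oxygens (on C4) is methylated. The feature the route exploits is the hidden tricarbonyl pattern of ring A: C7–C1–C2(O)–C3–CO2H is a 3-oxoglutarate unit, and C4(OMe)–C5(H)–C6(CH3) is an acetoacetyl unit whose carboxyl carbon keeps one methoxy group, so ring A can be closed across C3–C4 and C1–C6. Sensitive points are the two salicylic-type acids (decarboxylation), the aryl ester (solvolysis, and migration to the neighbouring C4'–OH under base), the methyl ether (no Lewis-acid dealkylation at the end) and the electron-rich trioxygenated ring B (oxidation). The problem is regiochemical and steric, not stereochemical: which carboxyl, which oxygen, and how to close a tetra-ortho-substituted ester under conditions the rest survives.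

## Retrosynthetic reasoning

**15 to 14.** All four acidic groups are released in one neutral operation. Both carboxyls and the oxygens on C2' and C4' are therefore carried as benzyl groups in 14; the chelated C2–OH of ring A needs no protection. Hydrogenolysis leaves the aryl ester and the methyl ether alone and avoids base (acyl migration) and heat (decarboxylation).

**14 to 12 and 4.** The bond cut is C7–O(C5'). It is not made through a crowded tetrahedral intermediate. In 12, C7 and the oxygen on C2 are tied together as a 1,3-benzodioxin-4-one, which on irradiation opens to the quinoketene 13. The ketene carbon is sp-hybridized and unhindered, and 4 offers a single free hydroxyl (on C5'), so the site of esterification is fixed. The same acetonide unit thus protects C2–OH, distinguishes C7 from the C3 carboxyl and serves as the acyl donor.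

**12 to 6 and 9 (key disconnection).** The bonds cut are C3–C4 and C1–C6 of ring A. These two cuts separate the 3-oxoglutarate part (C7, C1, C2, C3 and the C3 carboxyl) from the C4–C5–C6 part. In 6 the dioxinone ring makes the two α-carbons of the oxoglutarate chemically different: C3 is an acidic sp3 CH2, C1 is a vinylic CH that is nucleophilic only through the vinylogous enolate. The unsymmetrical dielectrophile 9 can therefore be taken up in one sense only. The CH2 attacks the ketene acetal carbon (C4, which keeps one methoxy group), and the dioxinone carbon then closes onto the ketone (C6, which brings the methyl group). One operation would give all five substituents of ring A, with no phenol methylation and no ester differentiation left to do. The forward reaction has to achieve substitution at a push–pull alkene (via 10) and carbon- rather than oxygen-cyclization.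

**6 to 5, and 9 to 7 and 8.** In 6 the bond between the exocyclic carbon and the ester carbonyl is cut, which leads back to the vinylogous enolate of 5. In 9 the bond between the acyl carbon and the alkene carbon is cut, which leads back to C-acylation of the ketene acetal 7 by 8.

**4 to 3 to 2 to 1.** The oxygen on C5' is introduced at the only unsubstituted ring position of 2 through the bromide 3. Compound 1 already holds every carbon of ring B, and its exhaustive benzylation to 2 sets the protecting groups needed in 14.

## Alternatives that were turned down

**Alternative 1:** the textbook disconnection of the depside ester between two finished rings. 3-Formyl-2-hydroxy-4-methoxy-6-methylbenzoic acid A1 would be coupled with 4 through a mixed anhydride or a carbodiimide to the aldehyde depside A2, followed by chlorite oxidation of the aldehyde and hydrogenolysis. It was turned down for three reasons. A1 needs formylation of an orsellinate (C3 against C5), discrimination of the C2 and C4 hydroxyls in the methylation and hydrolysis of a di-ortho-substituted benzoate, a longer sequence for ring A alone than the present route to 12. The coupling passes through a tetrahedral intermediate between a 2,6-disubstituted acyl donor and a 2,6-disubstituted phenol. An extra late oxidation is needed on the sensitive depside. The key step only joins two complete rings.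

**Alternative 2:** cut the C5'–O bond instead of the acyl–O bond. Friedel–Crafts acylation of 2 at C5' with an activated ring A carboxyl would give the benzophenone A3, and a Baeyer–Villiger oxidation would insert the oxygen by migration of ring B. It was turned down because both aryl groups carry ortho and para oxygen donors, so migratory aptitude does not clearly favour ring B. The tetra-ortho-substituted ketone is twisted and hindered towards both its formation and peracid addition. Electron-rich arenes invite ring oxidation by the peracid.

**Alternative 3:** build the hexasubstituted ring B by a Dötz benzannulation. The zerovalent chromium carbene complex A4 (Cr(CO)5 fragment) and the alkyne benzyl but-2-ynoate A5 would give the phenol A6, in which the only free hydroxyl is the one on C5', born from carbon monoxide. It was turned down because the regiochemistry requires the alkyne methyl carbon, not the ester carbon, next to the new phenol, and ynoates are poor and weakly selective partners. The methoxy group left on C2' by the carbene could not later be removed in the presence of the C4 methyl ether of ring A. Stoichiometric chromium and a multistep carbene synthesis would cost more than the commercial ring B skeleton 1.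

Key step: step 6

## Route

**Step 1**
Reactants: 1 2,4-dihydroxy-3,6-dimethylbenzoic acid
Product: 2 benzyl 2,4-bis(benzyloxy)-3,6-dimethylbenzoate
Conditions: BnBr (3.6 equiv), K2CO3, DMF, rt then 60 °C
Reagents that add atoms: benzyl bromide, BrCc1ccccc1
Why: Williamson-type alkylation; the carboxylate is esterified at room temperature before heating, which removes the risk of decarboxylation, and the two phenoxides (the chelated one last) follow at 60 °C.

**Step 2**
Reactants: 2 benzyl 2,4-bis(benzyloxy)-3,6-dimethylbenzoate
Product: 3 benzyl 2,4-bis(benzyloxy)-5-bromo-3,6-dimethylbenzoate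
Conditions: NBS, MeCN, 0 °C to rt, dark
Reagents that add atoms: N-bromosuccinimide, O=C1CCC(=O)N1Br
Why: Electrophilic aromatic bromination at the only free ring position, which is ortho and para to the two ether oxygens; polar solvent and absence of light keep the benzylic positions untouched.

**Step 3**
Reactants: 3 benzyl 2,4-bis(benzyloxy)-5-bromo-3,6-dimethylbenzoate
Product: 4 benzyl 2,4-bis(benzyloxy)-5-hydroxy-3,6-dimethylbenzoate
Conditions: Pd2(dba)3 (cat.), tBuXPhos, KOH, 1,4-dioxane/H2O, 100 °C; aq. HCl work-up
Reagents that add atoms: potassium hydroxide, [K+].[OH-]
Why: Buchwald–Hartwig-type hydroxylation; the bulky biaryl phosphine supports oxidative addition of zerovalent palladium into the di-ortho-substituted bromide and C–O reductive elimination, and the 2,6-disubstituted benzyl benzoate should resist saponification.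

**Step 4**
Reactants: 5 2,2,6-trimethyl-4H-1,3-dioxin-4-one
Product: 6 benzyl 2-(2,2-dimethyl-4-oxo-4H-1,3-dioxin-6-yl)acetate
Conditions: LiN(SiMe3)2 (2.1 equiv), THF, −78 °C; ClCO2Bn, −78 °C; aq. NH4Cl
Reagents that add atoms: benzyl chloroformate, O=C(Cl)OCc1ccccc1
Why: Vinylogous C-acylation of the lithium dienolate at the exocyclic (γ) carbon, the usual site of reaction of this dienolate with acyl electrophiles; the second equivalent of base is taken up by the more acidic product and prevents double acylation.

**Step 5**
Reactants: 7 1,1-dimethoxyethene, 8 acetyl chloride
Product: 9 4,4-dimethoxybut-3-en-2-one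
Conditions: pyridine, CH2Cl2, 0 °C
Reagents that add atoms: none
Why: C-acylation of an electron-rich ketene acetal by an acid chloride, the same reaction type as the acylation of enol ethers with acyl chlorides and pyridine; the base removes the proton from the dialkoxycarbenium intermediate and suppresses dealkylation to the β-keto ester.

**Step 6**
Reactants: 6 benzyl 2-(2,2-dimethyl-4-oxo-4H-1,3-dioxin-6-yl)acetate, 9 4,4-dimethoxybut-3-en-2-one
Product: 12 benzyl 7-methoxy-2,2,5-trimethyl-4-oxo-4H-1,3-benzodioxine-8-carboxylate, via enone adduct 10 (not isolated)
Conditions: LiN(SiMe3)2 (1.05 equiv), THF, −78 °C; 9, −78 °C to rt; AcOH (1.1 equiv); then Et3N (cat.), 4 Å MS, 50 °C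
Reagents that add atoms: none
Why: Proposed new method: the lithium enolate of 6, formed at the exocyclic CH2 (the only acidic site, since the second α-carbon of the masked 3-oxoglutarate is the vinylic CH of the dioxinone), should add to the ketene acetal carbon of 9 and expel methoxide (addition–elimination at a push–pull alkene), which makes the C3–C4 bond and leaves exactly one methoxy group on C4; after the acetic acid quench, triethylamine should deprotonate the doubly activated CH of 10, and the vinylogous enolate should attack the methyl ketone through the dioxinone carbon (C1–C6 bond), after which loss of water aromatizes ring A. The closest known reaction types are the [3+3] cyclocondensation of dialkyl 3-oxoglutarates with 1,3-dielectrophiles to 2-hydroxyisophthalates, the benzannulation of α-oxo ketene acetals with three-carbon dinucleophiles, and the amine-induced aromatization of 6-(2,4-dioxoalkyl)-1,3-dioxin-4-ones to benzodioxinones. The one ring closed is the carbocycle C1–C6, in a 6-exo-trig aldol mode (equivalently a 6π closure of the trienolate) after the intermolecular C3–C4 union. No stereocenter is formed, and the alkene geometry of 10 is of no consequence because it equilibrates through the enolate. Regioselectivity rests on the different character of the two nucleophilic carbons (CH2 first, vinylogous carbon second) and of the two electrophilic carbons (acetal carbon for the soft carbanion, ketone for the aldol). The selectivity most at stake is carbon- against oxygen-cyclization, that is aldol at the ketone against lactonization of the enolate oxygen onto the benzyl ester; the carbocyclic path is favoured by aromatization and by the mild amine base, and methoxide is neutralized before warming so that it cannot open the product.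

**Step 7**
Reactants: 12 benzyl 7-methoxy-2,2,5-trimethyl-4-oxo-4H-1,3-benzodioxine-8-carboxylate, 4 benzyl 2,4-bis(benzyloxy)-5-hydroxy-3,6-dimethylbenzoate
Product: 14 3-benzyl 1-[2,4-bis(benzyloxy)-5-(benzyloxycarbonyl)-3,6-dimethylphenyl] 2-hydroxy-4-methoxy-6-methylbenzene-1,3-dicarboxylate, via quinoketene 13 (not isolated)
Conditions: hν (300 nm), degassed CH2Cl2, rt
Reagents that add atoms: none
Why: Photochemical cycloreversion of the benzodioxinone (retro-hetero-Diels–Alder) should release acetone and the quinoketene 13, whose unhindered sp carbon is captured by the single free phenol of 4, the known photochemical acylation with benzodioxinones; the resulting enol tautomerizes to the chelated salicylate, and ring B has no free ortho or para position for a photo-Fries shift.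

**Step 8**
Reactants: 14 3-benzyl 1-[2,4-bis(benzyloxy)-5-(benzyloxycarbonyl)-3,6-dimethylphenyl] 2-hydroxy-4-methoxy-6-methylbenzene-1,3-dicarboxylate
Product: 15 hypothamnolic acid, 3-[(3-carboxy-2-hydroxy-4-methoxy-6-methylbenzoyl)oxy]-4,6-dihydroxy-2,5-dimethylbenzoic acid
Conditions: H2 (1 atm), Pd/C, EtOAc, rt
Reagents that add atoms: none
Why: Hydrogenolysis of two benzyl esters and two benzyl ethers under neutral conditions; the aryl ester and the methyl ether are inert, and the absence of base and heat avoids acyl migration to the C4' hydroxyl and decarboxylation.

## Compound list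

1 | 2,4-dihydroxy-3,6-dimethylbenzoic acid | Cc1cc(O)c(C)c(O)c1C(=O)O | starting material
2 | benzyl 2,4-bis(benzyloxy)-3,6-dimethylbenzoate | Cc1cc(OCc2ccccc2)c(C)c(OCc2ccccc2)c1C(=O)OCc1ccccc1 | intermediate
3 | benzyl 2,4-bis(benzyloxy)-5-bromo-3,6-dimethylbenzoate | Cc1c(Br)c(OCc2ccccc2)c(C)c(OCc2ccccc2)c1C(=O)OCc1ccccc1 | intermediate
4 | benzyl 2,4-bis(benzyloxy)-5-hydroxy-3,6-dimethylbenzoate | Cc1c(O)c(OCc2ccccc2)c(C)c(OCc2ccccc2)c1C(=O)OCc1ccccc1 | intermediate
5 | 2,2,6-trimethyl-4H-1,3-dioxin-4-one | CC1=CC(=O)OC(C)(C)O1 | starting material
6 | benzyl 2-(2,2-dimethyl-4-oxo-4H-1,3-dioxin-6-yl)acetate | CC1(C)OC(=O)C=C(CC(=O)OCc2ccccc2)O1 | intermediate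
7 | 1,1-dimethoxyethene | C=C(OC)OC | starting material
8 | acetyl chloride | CC(=O)Cl | starting material
9 | 4,4-dimethoxybut-3-en-2-one | CC(=O)C=C(OC)OC | intermediate
10 | benzyl (3E)-2-(2,2-dimethyl-4-oxo-4H-1,3-dioxin-6-yl)-3-methoxy-5-oxohex-3-enoate (racemic, configurationally labile at C2) | CC(=O)/C=C(/OC)C(C(=O)OCc1ccccc1)C1=CC(=O)OC(C)(C)O1 | intermediate
11 | not used |  | 
12 | benzyl 7-methoxy-2,2,5-trimethyl-4-oxo-4H-1,3-benzodioxine-8-carboxylate | COc1cc(C)c2C(=O)OC(C)(C)Oc2c1C(=O)OCc1ccccc1 | intermediate
13 | benzyl 2-methoxy-4-methyl-6-oxo-5-(oxomethylidene)cyclohexa-1,3-diene-1-carboxylate (quinoketene) | COC1=C(C(=O)OCc2ccccc2)C(=O)C(=C=O)C(C)=C1 | intermediate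
14 | 3-benzyl 1-[2,4-bis(benzyloxy)-5-(benzyloxycarbonyl)-3,6-dimethylphenyl] 2-hydroxy-4-methoxy-6-methylbenzene-1,3-dicarboxylate | COc1cc(C)c(C(=O)Oc2c(C)c(C(=O)OCc3ccccc3)c(OCc3ccccc3)c(C)c2OCc2ccccc2)c(O)c1C(=O)OCc1ccccc1 | intermediate
15 | hypothamnolic acid | COc1cc(C)c(C(=O)Oc2c(C)c(C(=O)O)c(O)c(C)c2O)c(O)c1C(=O)O | target

The number 11 is left unassigned; no compound carries it.

## Step count and least certain steps

Total step count: 8. Longest linear sequence: 5 steps (steps 1, 2, 3, 7, 8, from 1 to 15); the ring A branch (steps 4 or 5, then 6, 7, 8) is 4 steps long.

**Step 6 (key step, proposed new method).** The substitution at the push–pull alkene of 9 may be too slow for the stabilized enolate of 6. The ketone of 10, being the carbonyl of a vinylogous ester, may also resist the aldol closure, so that lactonization of the enolate oxygen onto the benzyl ester or plain recovery of 6 takes over. The fallback uses known chemistry, sets out from 6 and returns at 12. C-acetoacetylation of the sodium enolate of 6 with diketene (NaH, THF, 0 °C) should give benzyl 2-(2,2-dimethyl-4-oxo-4H-1,3-dioxin-6-yl)-3,5-dioxohexanoate F1, in which the reacting ketone is an ordinary β-diketone carbonyl. Triethylamine in CH2Cl2 should aromatize it with loss of water to benzyl 7-hydroxy-2,2,5-trimethyl-4-oxo-4H-1,3-benzodioxine-8-carboxylate F2. Its only free phenol would be methylated (MeI, K2CO3, acetone) to 12.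

**Step 7.** Capture of the quinoketene by the hindered, internally hydrogen-bonded phenol may be slow, so that ketene dimerization, hydration by adventitious water or secondary photoreactions of the benzyl groups compete. The fallback sets out from 12 and returns at 14. Opening of the acetonide with LiOH in THF/H2O at rt (the benzyl ester is di-ortho-substituted and should survive) would give 3-[(benzyloxy)carbonyl]-2-hydroxy-4-methoxy-6-methylbenzoic acid F3. This would be esterified with 4 through the mixed trifluoroacetic anhydride (TFAA, toluene, rt) to 14.

**Step 3.** Oxidative addition into the di-ortho-substituted, electron-rich bromide may be sluggish, and slow cleavage of the benzyl ester by hot hydroxide may compete. The fallback sets out from 2 and returns at 4. Rieche formylation of 2 at the free position (Cl2CHOMe, SnCl4, CH2Cl2, −78 to 0 °C) would give benzyl 2,4-bis(benzyloxy)-5-formyl-3,6-dimethylbenzoate F4. Dakin-type Baeyer–Villiger oxidation (mCPBA, CH2Cl2) would give the aryl formate benzyl 2,4-bis(benzyloxy)-5-(formyloxy)-3,6-dimethylbenzoate F5, which is cleaved in the same flask (K2CO3, MeOH, 0 °C) to 4.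

**Step 5.** Protonation of the acid-sensitive ketene acetal by the pyridinium salt and dealkylation of the acylated intermediate may lead to methyl esters instead of 9. The fallback sets out from 8 and returns at 9. Friedel–Crafts-type acylation of 1,1-dichloroethene with 8 (AlCl3, CH2Cl2, 0 °C), followed by loss of hydrogen chloride on distillation, would give 4,4-dichlorobut-3-en-2-one F6. Twofold addition–elimination with NaOMe (2 equiv, MeOH, 0 °C) would give 9.

## Further compounds

F1 | step 6 | benzyl 2-(2,2-dimethyl-4-oxo-4H-1,3-dioxin-6-yl)-3,5-dioxohexanoate | CC(=O)CC(=O)C(C(=O)OCc1ccccc1)C1=CC(=O)OC(C)(C)O1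
F2 | step 6 | benzyl 7-hydroxy-2,2,5-trimethyl-4-oxo-4H-1,3-benzodioxine-8-carboxylate | Cc1cc(O)c(C(=O)OCc2ccccc2)c2OC(C)(C)OC(=O)c12
F3 | step 7 | 3-[(benzyloxy)carbonyl]-2-hydroxy-4-methoxy-6-methylbenzoic acid | COc1cc(C)c(C(=O)O)c(O)c1C(=O)OCc1ccccc1
F4 | step 3 | benzyl 2,4-bis(benzyloxy)-5-formyl-3,6-dimethylbenzoate | Cc1c(C=O)c(OCc2ccccc2)c(C)c(OCc2ccccc2)c1C(=O)OCc1ccccc1
F5 | step 3 | benzyl 2,4-bis(benzyloxy)-5-(formyloxy)-3,6-dimethylbenzoate | Cc1c(OC=O)c(OCc2ccccc2)c(C)c(OCc2ccccc2)c1C(=O)OCc1ccccc1
F6 | step 5 | 4,4-dichlorobut-3-en-2-one | CC(=O)C=C(Cl)Cl
A1 | alternative 1 | 3-formyl-2-hydroxy-4-methoxy-6-methylbenzoic acid | COc1cc(C)c(C(=O)O)c(O)c1C=O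
A2 | alternative 1 | 2,4-bis(benzyloxy)-5-(benzyloxycarbonyl)-3,6-dimethylphenyl 3-formyl-2-hydroxy-4-methoxy-6-methylbenzoate | COc1cc(C)c(C(=O)Oc2c(C)c(C(=O)OCc3ccccc3)c(OCc3ccccc3)c(C)c2OCc2ccccc2)c(O)c1C=O
A3 | alternative 2 | benzyl 2,4-bis(benzyloxy)-5-{3-[(benzyloxy)carbonyl]-2-hydroxy-4-methoxy-6-methylbenzoyl}-3,6-dimethylbenzoate | COc1cc(C)c(C(=O)c2c(C)c(C(=O)OCc3ccccc3)c(OCc3ccccc3)c(C)c2OCc2ccccc2)c(O)c1C(=O)OCc1ccccc1
A4 | alternative 3 | pentacarbonyl[(2E)-3-(benzyloxy)-1-methoxy-2-methylprop-2-en-1-ylidene]chromium | COC(=[Cr](=C=O)(=C=O)(=C=O)(=C=O)=C=O)/C(C)=C/OCc1ccccc1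
A5 | alternative 3 | benzyl but-2-ynoate | CC#CC(=O)OCc1ccccc1
A6 | alternative 3 | benzyl 4-(benzyloxy)-5-hydroxy-2-methoxy-3,6-dimethylbenzoate | COc1c(C)c(OCc2ccccc2)c(O)c(C)c1C(=O)OCc1ccccc1
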